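**Retrosynthetic overview**
1. (+)-Neoolivil ⇒ all-trans oxolane-3,4-dicarboxylate. The two esters become the two CH2OH groups in the last step.
2. Oxolane diester ⇒ acyclic (2S,3S)-bis(4-hydroxy-3-methoxybenzyl)succinate + H2O. Both ring C–O bonds are made in one flask by double benzylic dehydrogenation and insertion of water, and C2/C5 are set here.
3. (2S,3S)-Succinate ⇒ C2-symmetric bis(imide) ⇒ oxidative enolate homocoupling of one Evans imide. This forms the C3–C4 bond and sets both backbone stereocentres.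
4. Imide ⇒ dihydroferulic acid + (R)-4-isopropyloxazolidinone (recovered later).
5. Ring order: both arenes are bought, and the oxolane is the only ring formed, in the penultimate step.

Assumption: the SMILES is read as (2R,3S,4S,5R), the C2-symmetric all-trans oxolane. Lignan locants are used in the comments: C7/C7′ = oxolane C2/C5, C8/C8′ = oxolane C3/C4.

**Step 1**
Reactants: 1 3-(4-hydroxy-3-methoxyphenyl)propanoic acid (dihydroferulic acid); 2 (4R)-4-isopropyl-1,3-oxazolidin-2-one
Product: 5 (4R)-3-{3-[4-(tert-butyldimethylsilyloxy)-3-methoxyphenyl]propanoyl}-4-isopropyl-1,3-oxazolidin-2-one, via 3-(4-hydroxy-3-methoxyphenyl)propanoic pivalic anhydride 3 (not isolated), via (4R)-3-[3-(4-hydroxy-3-methoxyphenyl)propanoyl]-4-isopropyl-1,3-oxazolidin-2-one 4 (not isolated)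
Conditions: PivCl (1.05 equiv), Et3N (4.5 equiv), THF, −20 °C, 1 h; LiCl (1.1 equiv), 2, −20 °C → rt, 6 h; then TBSCl (2.2 equiv), DMAP (5 mol %), rt, 4 h; aq. NaHCO3 wash
Reagents that add atoms: tert-butyldimethylsilyl chloride, CC(C)(C)[Si](C)(C)Cl; pivaloyl chloride, CC(C)(C)C(=O)Cl (pivaloyl group of 3 only)
Why: Mixed-anhydride N-acylation of an Evans oxazolidinone (Et3N/LiCl variant), in which the carboxylate is activated much faster than the guaiacol OH at −20 °C without DMAP, is followed by DMAP-catalysed phenol silylation in the same flask (the excess TBSCl covers transient silylation of pivalate, which the bicarbonate wash undoes), and no stereocentre is formed.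

**Step 2**
Reactants: 5 (4R)-3-{3-[4-(tert-butyldimethylsilyloxy)-3-methoxyphenyl]propanoyl}-4-isopropyl-1,3-oxazolidin-2-one (2 equiv)
Product: 7 (4R,4′R)-3,3′-{(2S,3S)-2,3-bis[4-(tert-butyldimethylsilyloxy)-3-methoxybenzyl]butanedioyl}bis(4-isopropyl-1,3-oxazolidin-2-one), via lithium (Z)-3-[4-(tert-butyldimethylsilyloxy)-3-methoxyphenyl]-1-[(4R)-4-isopropyl-2-oxo-1,3-oxazolidin-3-yl]prop-1-en-1-olate 6 (not isolated)
Conditions: LDA (1.05 equiv per 5), THF, −78 °C, 45 min; anhydrous CuCl2 (1.1 equiv) in DMF, −78 → 0 °C; chromatography/crystallisation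
Reagents that add atoms: lithium diisopropylamide, [Li+].CC(C)[N-]C(C)C (lithium of 6 only)
Why: In this oxidative homocoupling of a chelated (Z)-imide enolate (Cu(II) one-electron oxidation, then dimerisation), each α-carbon bonds on the face away from the isopropyl group, so two (R)-auxiliaries give the (2S,3S)-dimer, and the minor (2R,3S) diastereomer is separable.

**Step 3**
Reactants: 7 (4R,4′R)-3,3′-{(2S,3S)-2,3-bis[4-(tert-butyldimethylsilyloxy)-3-methoxybenzyl]butanedioyl}bis(4-isopropyl-1,3-oxazolidin-2-one)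
Product: 8 dimethyl (2S,3S)-2,3-bis(4-hydroxy-3-methoxybenzyl)butanedioate
Conditions: NaOMe (6 equiv), MeOH–dimethyl carbonate (1:1), 0 °C → rt, 3 h; 1 M HCl quench
Reagents that add atoms: sodium methoxide, C[O-].[Na+] (in methanol, CO)
Why: Methoxide transesterification of the N-acyloxazolidinones (dimethyl carbonate re-closes any endocyclically opened auxiliary so that it can still be cleaved exocyclically) also cleaves the base-labile aryl silyl ethers, and the short time at or below rt leaves the α-stereocentres intact.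

**Step 4**
Reactants: 8 dimethyl (2S,3S)-2,3-bis(4-hydroxy-3-methoxybenzyl)butanedioate
Product: 10 dimethyl (2R,3R,4R,5R)-2,5-bis(4-hydroxy-3-methoxyphenyl)oxolane-3,4-dicarboxylate (all-trans), via dimethyl (2R,3R)-2,3-bis[acetoxy(4-hydroxy-3-methoxyphenyl)methyl]butanedioate (benzylic epimers) 9 (not isolated)
Conditions: DDQ (2.0 equiv), AcOH–CH2Cl2 (1:1), 0 °C → rt, 1 h; strip CH2Cl2; then H2O (to AcOH–H2O 3:1), TFA (0.2 equiv), 40 °C, 3 h
Reagents that add atoms: water, O (ring oxygen); acetic acid, CC(=O)O (acetoxy groups of 9 only, released again)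
Why: Proposed new method: dehydrogenative "water stitching" of two benzylic CH2 groups – DDQ removes hydride from each 4-hydroxy-3-methoxybenzyl position (p-quinone-methide pathway) and acetic acid parks each electrophilic carbon as an acyloxy group, which loses a second hydride much less readily than a carbinol or ether, so no aryl ketone or furan forms while oxidant is present; water is admitted only after DDQ is spent, SN1/quinone-methide exchange turns one acetate into OH, and that OH captures the second benzylic quinone methide 5-exo to close the oxolane; benzylic C–O bonds para to a free phenol keep exchanging under the mild acid, and this reversible O-capture is expected to be much faster than the irreversible Friedel–Crafts and H-8-loss channels at 40 °C, so C2 and C5 equilibrate to the all-trans isomer dictated by the fixed C3/C4 centres; the closest known reaction types are DDQ benzylic acetoxylation/oxidation of 4-alkylphenols, water capture of the bis(quinone methide) formed in ferulate dehydrodimerisation, and acid cyclodehydration/epimerisation of 2,5-diaryloxolane lignans.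

**Step 5**
Reactants: 10 dimethyl (2R,3R,4R,5R)-2,5-bis(4-hydroxy-3-methoxyphenyl)oxolane-3,4-dicarboxylate
Product: 11 (+)-neoolivil, (2R,3S,4S,5R)-2,5-bis(4-hydroxy-3-methoxyphenyl)-3,4-bis(hydroxymethyl)oxolane
Conditions: LiAlH4 (6 equiv), THF, 0 °C → rt, 2 h; aq. Rochelle salt work-up
Reagents that add atoms: none
Why: LiAlH4 ester reduction (the excess covers the two phenols) is faster than base-induced β-elimination at 0 °C and touches no stereocentre (the C3/C4 descriptors change from R to S only through CIP priorities), and the neutral work-up avoids acid-induced rearrangement.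

**Compound list**
1 | 3-(4-hydroxy-3-methoxyphenyl)propanoic acid | COc1cc(CCC(=O)O)ccc1O | starting material
2 | (4R)-4-isopropyl-1,3-oxazolidin-2-one | CC(C)[C@@H]1COC(=O)N1 | starting material
3 | 3-(4-hydroxy-3-methoxyphenyl)propanoic pivalic anhydride | COc1cc(CCC(=O)OC(=O)C(C)(C)C)ccc1O | intermediate
4 | (4R)-3-[3-(4-hydroxy-3-methoxyphenyl)propanoyl]-4-isopropyl-1,3-oxazolidin-2-one | COc1cc(CCC(=O)N2[C@H](C(C)C)COC2=O)ccc1O | intermediate
5 | (4R)-3-{3-[4-(tert-butyldimethylsilyloxy)-3-methoxyphenyl]propanoyl}-4-isopropyl-1,3-oxazolidin-2-one | COc1cc(CCC(=O)N2[C@H](C(C)C)COC2=O)ccc1O[Si](C)(C)C(C)(C)C | intermediate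
6 | lithium (Z)-3-[4-(tert-butyldimethylsilyloxy)-3-methoxyphenyl]-1-[(4R)-4-isopropyl-2-oxo-1,3-oxazolidin-3-yl]prop-1-en-1-olate | [Li+].[O-]/C(=C\Cc1ccc(O[Si](C)(C)C(C)(C)C)c(OC)c1)N1[C@H](C(C)C)COC1=O | intermediate
7 | (4R,4′R)-3,3′-{(2S,3S)-2,3-bis[4-(tert-butyldimethylsilyloxy)-3-methoxybenzyl]butanedioyl}bis(4-isopropyl-1,3-oxazolidin-2-one) | O=C([C@@H](Cc1ccc(O[Si](C)(C)C(C)(C)C)c(OC)c1)[C@H](Cc1ccc(O[Si](C)(C)C(C)(C)C)c(OC)c1)C(=O)N1[C@H](C(C)C)COC1=O)N1[C@H](C(C)C)COC1=O | intermediate
8 | dimethyl (2S,3S)-2,3-bis(4-hydroxy-3-methoxybenzyl)butanedioate | COC(=O)[C@@H](Cc1ccc(O)c(OC)c1)[C@H](Cc1ccc(O)c(OC)c1)C(=O)OC | intermediate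
9 | dimethyl (2R,3R)-2,3-bis[acetoxy(4-hydroxy-3-methoxyphenyl)methyl]butanedioate, benzylic epimers | COC(=O)[C@@H](C(OC(C)=O)c1ccc(O)c(OC)c1)[C@H](C(OC(C)=O)c1ccc(O)c(OC)c1)C(=O)OC | intermediate
10 | dimethyl (2R,3R,4R,5R)-2,5-bis(4-hydroxy-3-methoxyphenyl)oxolane-3,4-dicarboxylate | COc1cc([C@@H]2O[C@@H](c3ccc(O)c(OC)c3)[C@H](C(=O)OC)[C@H]2C(=O)OC)ccc1O | intermediate
11 | (+)-neoolivil, (2R,3S,4S,5R) | COc1cc([C@@H]2O[C@@H](c3ccc(O)c(OC)c3)[C@H](CO)[C@H]2CO)ccc1O | target

**Totals:** 5 steps; longest linear sequence 5 steps.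

**Steps most likely to fail, with fallbacks**

**Step 2.** The risks are α-chlorination, modest conversion, or modest diastereoselectivity in the radical dimerisation. The fallback replaces auxiliary control by resolution. It sets out from 1 and comes back to the route at 8. Fischer esterification (MeOH, cat. H2SO4, reflux) gives methyl 3-(4-hydroxy-3-methoxyphenyl)propanoate F1. TBSCl/imidazole (DMF, rt) then gives methyl 3-[4-(tert-butyldimethylsilyloxy)-3-methoxyphenyl]propanoate F2. Ester-enolate oxidative dimerisation (LDA, then CuBr2, THF, −78 °C), with the meso isomer removed by chromatography, gives racemic dimethyl (2S*,3S*)-2,3-bis[4-(tert-butyldimethylsilyloxy)-3-methoxybenzyl]butanedioate F3. TBAF/AcOH (THF, 0 °C) gives racemic dimethyl (2S*,3S*)-2,3-bis(4-hydroxy-3-methoxybenzyl)butanedioate F4. Preparative chiral SFC of this racemate delivers 8.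

**Step 3.** The risks are endocyclic opening of the hindered imides and partial epimerisation at C8/C8′ by methoxide. The fallback uses hydrolysis followed by esterification. It sets out from 7 and comes back at 8. LiOH/H2O2 (THF–H2O, 0 °C → rt) cleaves the imides exocyclically without epimerisation and also removes the aryl silyl ethers. This gives (2S,3S)-2,3-bis(4-hydroxy-3-methoxybenzyl)butanedioic acid F5. SOCl2/MeOH (0 °C → rt) esterifies this diacid to 8.

**Step 4 (the new step).** There are four risks: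
- Friedel–Crafts closure of a benzylic cation onto the other arene, giving an aryltetralin.
- Loss of H-8, giving a benzylidene succinate.
- Capture by the C9′ ester, giving a γ-lactone.
- Over-oxidation if DDQ survives into the aqueous stage.

The fallback uses known chemistry only. It sets out from 8 and comes back at 10. Ac2O/pyridine gives dimethyl (2S,3S)-2,3-bis(4-acetoxy-3-methoxybenzyl)butanedioate F6. Wohl–Ziegler bromination (NBS 2.1 equiv, AIBN, PhCF3, 80 °C) gives dimethyl (2S,3S)-2,3-bis[(4-acetoxy-3-methoxyphenyl)bromomethyl]butanedioate F7 as benzylic epimers. In the silver-assisted hydrolysis (Ag2CO3, acetone–H2O) the first-formed alcohol displaces the second bromide. This gives dimethyl (3R,4R)-2,5-bis(4-acetoxy-3-methoxyphenyl)oxolane-3,4-dicarboxylate F8 as C2/C5 epimers. Pyrrolidine (MeCN, rt) removes the aryl acetates to give dimethyl (3R,4R)-2,5-bis(4-hydroxy-3-methoxyphenyl)oxolane-3,4-dicarboxylate F9 as the C2/C5 epimer mixture. BF3·OEt2 (CH2Cl2, −20 °C), the established Lewis-acid epimerisation of 2,5-diaryloxolane lignans, converges this mixture on 10.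

**Further compounds**
F1 | step 2 | methyl 3-(4-hydroxy-3-methoxyphenyl)propanoate | COc1cc(CCC(=O)OC)ccc1O
F2 | step 2 | methyl 3-[4-(tert-butyldimethylsilyloxy)-3-methoxyphenyl]propanoate | COc1cc(CCC(=O)OC)ccc1O[Si](C)(C)C(C)(C)C
F3 | step 2 | racemic dimethyl (2S*,3S*)-2,3-bis[4-(tert-butyldimethylsilyloxy)-3-methoxybenzyl]butanedioate | COC(=O)[C@@H](Cc1ccc(O[Si](C)(C)C(C)(C)C)c(OC)c1)[C@H](Cc1ccc(O[Si](C)(C)C(C)(C)C)c(OC)c1)C(=O)OC.COC(=O)[C@H](Cc1ccc(O[Si](C)(C)C(C)(C)C)c(OC)c1)[C@@H](Cc1ccc(O[Si](C)(C)C(C)(C)C)c(OC)c1)C(=O)OC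
F4 | step 2 | racemic dimethyl (2S*,3S*)-2,3-bis(4-hydroxy-3-methoxybenzyl)butanedioate | COC(=O)[C@@H](Cc1ccc(O)c(OC)c1)[C@H](Cc1ccc(O)c(OC)c1)C(=O)OC.COC(=O)[C@H](Cc1ccc(O)c(OC)c1)[C@@H](Cc1ccc(O)c(OC)c1)C(=O)OC
F5 | step 3 | (2S,3S)-2,3-bis(4-hydroxy-3-methoxybenzyl)butanedioic acid | OC(=O)[C@@H](Cc1ccc(O)c(OC)c1)[C@H](Cc1ccc(O)c(OC)c1)C(=O)O
F6 | step 4 | dimethyl (2S,3S)-2,3-bis(4-acetoxy-3-methoxybenzyl)butanedioate | COC(=O)[C@@H](Cc1ccc(OC(C)=O)c(OC)c1)[C@H](Cc1ccc(OC(C)=O)c(OC)c1)C(=O)OC
F7 | step 4 | dimethyl (2S,3S)-2,3-bis[(4-acetoxy-3-methoxyphenyl)bromomethyl]butanedioate, benzylic epimers | COC(=O)[C@@H](C(Br)c1ccc(OC(C)=O)c(OC)c1)[C@H](C(Br)c1ccc(OC(C)=O)c(OC)c1)C(=O)OC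
F8 | step 4 | dimethyl (3R,4R)-2,5-bis(4-acetoxy-3-methoxyphenyl)oxolane-3,4-dicarboxylate, C2/C5 epimers | COc1cc(C2OC(c3ccc(OC(C)=O)c(OC)c3)[C@H](C(=O)OC)[C@H]2C(=O)OC)ccc1OC(C)=O
F9 | step 4 | dimethyl (3R,4R)-2,5-bis(4-hydroxy-3-methoxyphenyl)oxolane-3,4-dicarboxylate, C2/C5 epimers | COc1cc(C2OC(c3ccc(O)c(OC)c3)[C@H](C(=O)OC)[C@H]2C(=O)OC)ccc1O
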